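**Plan**
- Retrosynthetic cuts, in order: the C–Br and C–Cl bonds (anti addition of BrCl to a ring A alkene); then both C–C bonds joining the bridgeheads C1 and C4 of the 7-oxabicyclo[2.2.1]heptane to its two-carbon bridge C2(spiro)–C3(CMe2); then the ring A alkene and the carbinol C–C bond.
- Enabling feature: C1–O7–C4 with the C5–C6 bridge is a furan, and C2–C3 is the isopropylidene C=C of a terpinolene-type ring. The 2'-oxygen lies syn to C1 on ring A and exo on C2, two bonds from the C1 methyl carbon, so that carbon can act as an O–CH(OMe) link from the 2'-oxygen to furan C2.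
- Forward order: enal 7, asymmetric methallylboration, ring A by metathesis (10), mixed furfural acetal 12, then a pressure-driven intramolecular furan cycloaddition that closes the carbocycle and the tether ring at once (14 after diimide).
- Helper removal: the acetal carbon becomes the C1 methyl group (dithiolane, Raney nickel), which frees the 2'-OH for acetylation; BrCl addition ends the route.
- Stereochemistry: C2' from the catalyst-controlled allylboration; C2, C1 and C4 from C2' through the tether (syn face, exo link); C4' and C5' from anti addition steered by the ring A substituents.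

Key step: step 6

Remark: the facial sense of the phosphoric acid-catalysed allylboration is assumed to follow that known for benzaldehyde (if the enal responds oppositely, the antipodal catalyst is used), and 12 to 14 are carried as both epimers at the acetal carbon, a centre that is erased in steps 7 to 9.

Locants for the spiro compounds: unprimed = 7-oxabicyclo[2.2.1]heptane (C1 bridgehead next to the spiro carbon C2, C3 = CMe2, C4 = CH bridgehead); primed = ring A (C1' = spiro carbon, C2' = carbinol carbon).

**Step 1**
Reactants: 1 3-methylbut-2-enal; 2 cyclohexylamine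
Product: 3 (E)-N-cyclohexyl-3-methylbut-2-en-1-imine
Conditions: 2 (1.05 eq), K2CO3, Et2O, 0 °C → rt; distillation
Reagents that add atoms: none
Why: Imine formation from an aldehyde and a primary amine should give the 1-azadiene that allows γ-deprotonation in the next step.

**Step 2**
Reactants: 3 (E)-N-cyclohexyl-3-methylbut-2-en-1-imine; 4 allyl bromide
Product: 7 2-(propan-2-ylidene)pent-4-enal, via α-allylated imine 5 (not isolated), via deconjugated aldehyde 6 (not isolated)
Conditions: LiN(iPr)2, THF, −78 → 0 °C; 4, −78 °C → rt; aq. oxalic acid, Et2O, rt; DBU (cat.), CH2Cl2, rt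
Reagents that add atoms: water, O
Why: The 1-azapentadienyl anion formed by γ-deprotonation should be alkylated at the α-carbon (α-alkylation of a metalated unsaturated imine), and hydrolysis followed by base-mediated double-bond migration through the dienol should give the conjugated, tetrasubstituted enal.

**Step 3**
Reactants: 7 2-(propan-2-ylidene)pent-4-enal; 8 4,4,5,5-tetramethyl-2-(2-methylprop-2-en-1-yl)-1,3,2-dioxaborolane
Product: 9 (4S)-2-methyl-5-(propan-2-ylidene)octa-1,7-dien-4-ol
Conditions: (S)-3,3'-bis(2,4,6-triisopropylphenyl)-1,1'-binaphthyl-2,2'-diyl hydrogen phosphate (5 mol%), toluene, 4 Å MS, −30 °C; aqueous work-up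
Reagents that add atoms: none
Why: Chiral phosphoric acid-catalysed allylboration should proceed through a closed chair transition state in which the catalyst binds the boronate oxygen and the formyl hydrogen, delivering the methallyl group to the Si face of the aldehyde and setting the (S)-carbinol.

**Step 4**
Reactants: 9 (4S)-2-methyl-5-(propan-2-ylidene)octa-1,7-dien-4-ol
Product: 10 (1S)-3-methyl-6-(propan-2-ylidene)cyclohex-3-en-1-ol
Conditions: second-generation Grubbs catalyst RuCl2(=CHPh)(PCy3)(H2IMes) (3 mol%), CH2Cl2 (0.01 M), 40 °C
Reagents that add atoms: none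
Why: Ring-closing metathesis should join the monosubstituted and the 1,1-disubstituted alkene into the trisubstituted cyclohexene, while the tetrasubstituted isopropylidene is inert and the carbinol centre is untouched.

**Step 5**
Reactants: 10 (1S)-3-methyl-6-(propan-2-ylidene)cyclohex-3-en-1-ol; 11 2-(dimethoxymethyl)furan
Product: 12 2-(methoxy{[(1S)-3-methyl-6-(propan-2-ylidene)cyclohex-3-en-1-yl]oxy}methyl)furan
Conditions: 11 (3 eq), pyridinium p-toluenesulfonate (5 mol%), benzene, 5 Å MS, 45 °C
Reagents that add atoms: none
Why: Acid-catalysed transacetalisation, driven by uptake of methanol on the sieves, should exchange one methoxy group for the secondary alcohol and so attach the furan through a two-atom O–CH(OMe) link without touching the carbinol centre.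

**Step 6**
Reactants: 12 2-(methoxy{[(1S)-3-methyl-6-(propan-2-ylidene)cyclohex-3-en-1-yl]oxy}methyl)furan
Product: 14 saturated tetracyclic methyl acetal (1S,2S,4R,2'S), via oxanorbornene cycloadduct 13 (not isolated)
Conditions: CH2Cl2 (0.05 M), 2,6-di-tert-butyl-4-methylpyridine (5 mol%), 13 kbar, 45 °C, 72 h; decompression at 0 °C; then KO2CN=NCO2K, AcOH, MeOH–CH2Cl2, 0 °C
Reagents that add atoms: none
Why: Proposed new method: an intramolecular Diels–Alder reaction of the furan onto an unactivated, unstrained tetrasubstituted alkene, argued from the concerted suprafacial [4+2] mechanism, whose strongly negative activation and reaction volumes let 13 kbar both accelerate the addition and shift its unfavourable equilibrium, after which diimide saturates the strained C=C of 13 before cycloreversion can set in; the closest known reaction type is the high-pressure intramolecular furan Diels–Alder reaction of 2-furfuryl ethers with unactivated mono- and disubstituted alkenes and with tetrasubstituted alkenes activated only by ring strain. The six-membered carbocycle of the 7-oxanorbornene closes by the [4+2] cycloaddition itself (furan C2 to the ring carbon that becomes the spiro centre, furan C5 to the CMe2 carbon), and the five-membered acetal ring closes as the fused ring of the three-atom tether. The spiro centre is controlled by the carbinol carbon: allylic 1,3-strain with the isopropylidene methyl holds the C–O bond axial, so the two-atom link can deliver furan C2 only to the alkene face syn to oxygen. Both bridgeheads are controlled by the tether, which can span the new bond only when it lies exo, that is syn to the oxygen bridge, and this places the carbinol carbon on the side of the bridge oxygen as in the target. The step needs site selectivity for the exocyclic alkene over the ring alkene, which the short tether should secure because addition to the ring alkene would need a four-atom link and a six-membered tether ring, an arrangement that unactivated furan cycloadditions tolerate poorly. The acetal methoxy group adds a gem-substituent effect, and the hindered pyridine keeps the acid-labile furfuryl acetal intact under pressure.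

**Step 7**
Reactants: 14 saturated tetracyclic methyl acetal (1S,2S,4R,2'S)
Product: 15 (1S,2S,4R,2'S)-1-(1,3-dithiolan-2-yl)-3,3,4'-trimethylspiro[7-oxabicyclo[2.2.1]heptane-2,1'-cyclohexan]-4'-en-2'-ol
Conditions: HSCH2CH2SH (3 eq), BF3·OEt2 (1.2 eq), CH2Cl2, −30 → 0 °C
Reagents that add atoms: ethane-1,2-dithiol, SCCS
Why: Lewis acid-mediated transthioacetalisation should ionise the cyclic acetal, open the tether ring through the sulfur-stabilised cation and close the dithiolane, which frees the 2'-hydroxyl and leaves all four stereocentres untouched.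

**Step 8**
Reactants: 15 (1S,2S,4R,2'S)-1-(1,3-dithiolan-2-yl)-3,3,4'-trimethylspiro[7-oxabicyclo[2.2.1]heptane-2,1'-cyclohexan]-4'-en-2'-ol
Product: 16 (1S,2S,4R,2'S)-1-(1,3-dithiolan-2-yl)-3,3,4'-trimethylspiro[7-oxabicyclo[2.2.1]heptane-2,1'-cyclohexan]-4'-en-2'-yl acetate
Conditions: Ac2O, pyridine, 4-(dimethylamino)pyridine (cat.), CH2Cl2, rt
Reagents that add atoms: acetic anhydride, CC(=O)OC(C)=O
Why: Nucleophile-catalysed acylation should esterify the hindered secondary alcohol with retention, and doing it before desulfurisation excludes nickel-mediated dehydrogenation of the free carbinol.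

**Step 9**
Reactants: 16 (1S,2S,4R,2'S)-1-(1,3-dithiolan-2-yl)-3,3,4'-trimethylspiro[7-oxabicyclo[2.2.1]heptane-2,1'-cyclohexan]-4'-en-2'-yl acetate
Product: 17 (1S,2S,4R,2'S)-1,3,3,4'-tetramethylspiro[7-oxabicyclo[2.2.1]heptane-2,1'-cyclohexan]-4'-en-2'-yl acetate
Conditions: Raney nickel (Ni, W-2 grade, deactivated in acetone), EtOH, 40 °C
Reagents that add atoms: none
Why: Reductive desulfurisation of the dithiolane should turn the former tether carbon into the C1 methyl group, while the trisubstituted alkene, the acetate and the ether bridge are inert on deactivated nickel.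

**Step 10**
Reactants: 17 (1S,2S,4R,2'S)-1,3,3,4'-tetramethylspiro[7-oxabicyclo[2.2.1]heptane-2,1'-cyclohexan]-4'-en-2'-yl acetate
Product: 18 (1S,2S,4R,2'S,4'S,5'S)-5'-bromo-4'-chloro-1,3,3,4'-tetramethylspiro[7-oxabicyclo[2.2.1]heptane-2,1'-cyclohexan]-2'-yl acetate
Conditions: N-bromosuccinimide (1.05 eq), HCl (1.0 M in Et2O, 1.05 eq), CH2Cl2, −78 °C
Reagents that add atoms: N-bromosuccinimide, O=C1CCC(=O)N1Br; hydrogen chloride, Cl
Why: Anti bromochlorination through a bromonium ion should place chloride on the tertiary carbon, with the bromonium ion forming on the ring face syn to the acetoxy group and away from the endo methyl of the CMe2 group and chloride entering axially from the opposite face (where only the carbinol hydrogen is syn-axial, the other face being screened by the axial acetate), which sets 4'S and 5'S.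

**Compound list**
1 | 3-methylbut-2-enal | CC(C)=CC=O | starting material
2 | cyclohexylamine | NC1CCCCC1 | starting material
3 | (E)-N-cyclohexyl-3-methylbut-2-en-1-imine | CC(C)=C/C=N/C1CCCCC1 | intermediate
4 | allyl bromide (3-bromoprop-1-ene) | C=CCBr | starting material
5 | N-cyclohexyl-2-(prop-1-en-2-yl)pent-4-en-1-imine (racemic; not isolated) | C=CCC(/C=N/C1CCCCC1)C(C)=C | intermediate
6 | 2-(prop-1-en-2-yl)pent-4-enal (racemic; not isolated) | C=CCC(C=O)C(C)=C | intermediate
7 | 2-(propan-2-ylidene)pent-4-enal | C=CCC(C=O)=C(C)C | intermediate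
8 | 4,4,5,5-tetramethyl-2-(2-methylprop-2-en-1-yl)-1,3,2-dioxaborolane | CC(=C)CB1OC(C)(C)C(C)(C)O1 | starting material
9 | (4S)-2-methyl-5-(propan-2-ylidene)octa-1,7-dien-4-ol | O[C@@H](CC(C)=C)C(=C(C)C)CC=C | intermediate
10 | (1S)-3-methyl-6-(propan-2-ylidene)cyclohex-3-en-1-ol | O[C@H]1CC(C)=CCC1=C(C)C | intermediate
11 | 2-(dimethoxymethyl)furan | COC(OC)c1ccco1 | starting material
12 | 2-(methoxy{[(1S)-3-methyl-6-(propan-2-ylidene)cyclohex-3-en-1-yl]oxy}methyl)furan; both epimers at the acetal carbon | COC(O[C@H]1CC(C)=CCC1=C(C)C)c1ccco1 | intermediate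
13 | oxanorbornene cycloadduct (1S,2S,4R,2'S): 3,3,4'-trimethylspiro[7-oxabicyclo[2.2.1]hept-5-ene-2,1'-cyclohex-4'-ene] whose C1 carries a CH(OMe) carbon bonded through O to C2' (cis-fused 2-methoxytetrahydrofuran, exo to the oxygen bridge); not isolated | COC1O[C@H]2CC(C)=CC[C@]23C(C)(C)[C@H]4C=C[C@]31O4 | intermediate
14 | saturated tetracyclic methyl acetal (1S,2S,4R,2'S): as 13 with C5–C6 single | COC1O[C@H]2CC(C)=CC[C@]23C(C)(C)[C@H]4CC[C@]31O4 | intermediate
15 | (1S,2S,4R,2'S)-1-(1,3-dithiolan-2-yl)-3,3,4'-trimethylspiro[7-oxabicyclo[2.2.1]heptane-2,1'-cyclohexan]-4'-en-2'-ol | O[C@H]1CC(C)=CC[C@]12C(C)(C)[C@H]1CC[C@]2(C3SCCS3)O1 | intermediate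
16 | (1S,2S,4R,2'S)-1-(1,3-dithiolan-2-yl)-3,3,4'-trimethylspiro[7-oxabicyclo[2.2.1]heptane-2,1'-cyclohexan]-4'-en-2'-yl acetate | CC(=O)O[C@H]1CC(C)=CC[C@]12C(C)(C)[C@H]1CC[C@]2(C3SCCS3)O1 | intermediate
17 | (1S,2S,4R,2'S)-1,3,3,4'-tetramethylspiro[7-oxabicyclo[2.2.1]heptane-2,1'-cyclohexan]-4'-en-2'-yl acetate | CC(=O)O[C@H]1CC(C)=CC[C@]12C(C)(C)[C@H]1CC[C@]2(C)O1 | intermediate
18 | (1S,2S,4R,2'S,4'S,5'S)-5'-bromo-4'-chloro-1,3,3,4'-tetramethylspiro[7-oxabicyclo[2.2.1]heptane-2,1'-cyclohexan]-2'-yl acetate | CC(=O)O[C@H]1C[C@](C)(Cl)[C@@H](Br)C[C@]12C(C)(C)[C@H]1CC[C@]2(C)O1 | target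

**Totals**
Total step count: 10. Longest linear sequence: 10 steps (1 to 18).

**Steps most likely to fail**

1. Step 6 (proposed new method). What may go wrong: the cycloaddition may stay too slow even under pressure, or the adduct may revert on decompression faster than diimide intercepts it, or the furan may add to the ring alkene. Fallback with known chemistry, from 10 back to 15: 10 is acylated with diketene (Et3N, 4-(dimethylamino)pyridine cat., CH2Cl2, 0 °C) to the acetoacetate F1. Base-catalysed Michael addition of F1 to acrolein (K2CO3 cat., 0 °C) gives the keto aldehyde ester F2. Deacylative diazo transfer (4-acetamidobenzenesulfonyl azide, DBU, MeCN, 0 °C) gives the α-diazo ester F3. Rh2(OAc)4 (1 mol%, CH2Cl2, slow addition, rt) then starts the carbenoid, carbonyl ylide, intramolecular [3+2] cascade: the aldehyde oxygen closes a five-membered ylide onto the carbenoid, and this electron-poor, ester-stabilised ylide should add irreversibly to the electron-rich tetrasubstituted alkene through the same three-atom tether. This would form the same two C–C bonds with the same syn and exo sense and give the saturated lactone F4 directly. iBu2AlH (CH2Cl2, −78 °C) reduces F4 to the lactol F5, which under the conditions of step 7 gives 15.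

2. Step 10. What may go wrong: opening of the bromonium ion by chloride at the secondary carbon or from both faces, or capture by the neighbouring acetate carbonyl. Fallback, from 17 back to 18: N-bromosuccinimide in THF–water (0 °C) uses water as a small, abundant nucleophile to give the anti bromohydrin acetate F6 (OH on the tertiary carbon). Anhydrous HCl in CH2Cl2 (−30 °C) then replaces the tertiary hydroxyl by chloride with retention, because the anti bromine assists ionisation through the bromonium ion and chloride re-enters from the face opposite to bromine, giving 18.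

3. Step 5. What may go wrong: acid-promoted ionisation of the tertiary-allylic carbinol (loss or 1,3-shift of oxygen) and scrambling to symmetrical acetals. Fallback, from 10 back to 15: 10 is esterified with furan-2-carbonyl chloride (pyridine, 4-(dimethylamino)pyridine cat.) to the furoate F7. Reductive acetylation of F7 (iBu2AlH, CH2Cl2, −78 °C; then Ac2O, pyridine, 4-(dimethylamino)pyridine) gives the α-acetoxy ether F8 under non-acidic conditions. F8 is taken through the pressure cycloaddition of step 6 to the unsaturated acetoxy acetal F9, which is reduced without isolation by diimide from 2-nitrobenzenesulfonyl hydrazide and Et3N in CH2Cl2 to the saturated acetoxy acetal F10. The conditions of step 7 convert F10 into 15.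

**Further compounds**
F1 | step 6 | (1S)-3-methyl-6-(propan-2-ylidene)cyclohex-3-en-1-yl 3-oxobutanoate | CC(=O)CC(=O)O[C@H]1CC(C)=CCC1=C(C)C
F2 | step 6 | (1S)-3-methyl-6-(propan-2-ylidene)cyclohex-3-en-1-yl 2-acetyl-5-oxopentanoate | CC(=O)C(CCC=O)C(=O)O[C@H]1CC(C)=CCC1=C(C)C
F3 | step 6 | (1S)-3-methyl-6-(propan-2-ylidene)cyclohex-3-en-1-yl 2-diazo-5-oxopentanoate | [N-]=[N+]=C(CCC=O)C(=O)O[C@H]1CC(C)=CCC1=C(C)C
F4 | step 6 | saturated tetracyclic lactone (1S,2S,4R,2'S): as 14 with C=O in place of CH(OMe) | O=C1O[C@H]2CC(C)=CC[C@]23C(C)(C)[C@H]4CC[C@]31O4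
F5 | step 6 | saturated tetracyclic lactol (1S,2S,4R,2'S): as 14 with OH in place of OMe | OC1O[C@H]2CC(C)=CC[C@]23C(C)(C)[C@H]4CC[C@]31O4
F6 | step 10 | (1S,2S,4R,2'S,4'S,5'S)-5'-bromo-4'-hydroxy-1,3,3,4'-tetramethylspiro[7-oxabicyclo[2.2.1]heptane-2,1'-cyclohexan]-2'-yl acetate | CC(=O)O[C@H]1C[C@](C)(O)[C@@H](Br)C[C@]12C(C)(C)[C@H]1CC[C@]2(C)O1
F7 | step 5 | (1S)-3-methyl-6-(propan-2-ylidene)cyclohex-3-en-1-yl furan-2-carboxylate | O=C(O[C@H]1CC(C)=CCC1=C(C)C)c1ccco1
F8 | step 5 | furan-2-yl{[(1S)-3-methyl-6-(propan-2-ylidene)cyclohex-3-en-1-yl]oxy}methyl acetate | CC(=O)OC(O[C@H]1CC(C)=CCC1=C(C)C)c1ccco1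
F9 | step 5 | oxanorbornene cycloadduct (1S,2S,4R,2'S): as 13 with OAc in place of OMe | CC(=O)OC1O[C@H]2CC(C)=CC[C@]23C(C)(C)[C@H]4C=C[C@]31O4
F10 | step 5 | saturated tetracyclic acetoxy acetal (1S,2S,4R,2'S): as 14 with OAc in place of OMe | CC(=O)OC1O[C@H]2CC(C)=CC[C@]23C(C)(C)[C@H]4CC[C@]31O4
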